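**Retrosynthetic overview**
1. C5' carbinol ⇐ C5' ketone by a reagent-controlled 1,2-reduction in the last step. While it is a ketone, the 6',7'-alkene is an enone and stays out of the epoxidation.
2. Oxirane ⇐ 2',3'-alkene of the complete, already O-linked C10 chain, by late-stage asymmetric epoxidation, as the plant is presumed to oxidize its geranyl ether.
3. Aryl–O–C1' ether ⇐ 7-hydroxy-8-methoxycoumarin + (E)-allylic chloride; C4'–C5' bond ⇐ isoprene + 3-methylbut-2-enoyl chloride (C5 + C5).
4. Pyranone ring ⇐ ortho-hydroxycinnamate by trans→cis isomerization and lactonization.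
5. Ring order: pyranone first (step 1), oxirane second (step 4); no protecting groups.

Assumption: the plant is presumed to close the coumarin from an ortho-hydroxycinnamate, O-alkylate it with the C10 chain, oxidize C5' and epoxidize the 2',3'-alkene last; primed locants number the side chain from the ether carbon.

**Step 1**
Reactants: 1 2,4-dihydroxy-3-methoxybenzaldehyde; 2 ethyl (triphenylphosphoranylidene)acetate
Product: 5 7-hydroxy-8-methoxy-2H-chromen-2-one, via ethyl (E)-2,4-dihydroxy-3-methoxycinnamate 3 (not isolated), via ethyl (Z)-2,4-dihydroxy-3-methoxycinnamate 4 (not isolated)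
Conditions: PhNEt2, 215 °C (reflux), 5 h
Reagents that add atoms: none
Why: One-pot Wittig olefination–lactonization: the stabilized ylide gives the trans-2-hydroxycinnamate, which at this temperature isomerizes to the cis ester and closes to the lactone with loss of ethanol, the laboratory copy of the plant's coumarin ring closure; no stereocenter is formed.

**Step 2**
Reactants: 6 3-methylbut-2-enoyl chloride; 7 isoprene (2-methylbuta-1,3-diene)
Product: 8 (2E)-1-chloro-3,7-dimethylocta-2,6-dien-5-one
Conditions: SnCl4 (0.2 equiv), excess 7, CH2Cl2, −78 °C, 1 h; cold aq. NaHCO3 quench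
Reagents that add atoms: none
Why: Lewis-acid chloroacylation of a 1,3-diene (Friedel–Crafts-type acylation of an alkene): the activated acid chloride attacks C1 of s-trans isoprene, the methyl-stabilized allyl cation takes chloride back at C4, and the 1,4-adduct therefore carries the E geometry dictated by the s-trans diene; the cold quench limits re-ionization of the tertiary 1,2-adduct and thus E/Z scrambling.

**Step 3**
Reactants: 5 7-hydroxy-8-methoxy-2H-chromen-2-one; 8 (2E)-1-chloro-3,7-dimethylocta-2,6-dien-5-one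
Product: 9 7-{[(2E)-3,7-dimethyl-5-oxoocta-2,6-dien-1-yl]oxy}-8-methoxy-2H-chromen-2-one
Conditions: K2CO3 (1.05 equiv), NaI (0.1 equiv), DMF, 0 to 20 °C
Reagents that add atoms: none
Why: Williamson etherification (iodide-catalyzed SN2) of the acidic 7-OH (pKa about 8) at the primary allylic carbon with retention of the E-alkene; only one equivalent of weak base is present, so the doubly activated C4' methylene is not enolized, and no stereocenter is formed.

**Step 4**
Reactants: 9 7-{[(2E)-3,7-dimethyl-5-oxoocta-2,6-dien-1-yl]oxy}-8-methoxy-2H-chromen-2-one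
Product: 10 8-methoxy-7-{[(2R,3R)-3-methyl-3-(4-methyl-2-oxopent-3-en-1-yl)oxiran-2-yl]methoxy}-2H-chromen-2-one
Conditions: D-fructose-derived Shi ketone (1,2:4,5-di-O-isopropylidene-β-D-erythro-hexo-2,3-diulo-2,6-pyranose, 3 equiv, regenerated), Oxone (2KHSO5·KHSO4·K2SO4), NaHCO3, MeCN/aq. Na2EDTA, 0 °C, pH 7.5–8
Reagents that add atoms: potassium peroxymonosulfate (active salt of Oxone), [K+].[O-]S(=O)(=O)OO
Why: Shi asymmetric epoxidation: the electrophilic chiral dioxirane oxidizes only the isolated trisubstituted 2',3'-alkene because the 6',7'-alkene is deactivated as an enone and the coumarin 3,4-alkene is electron-poor; the spiro transition state of the D-fructose-derived ketone gives the (2R,3R)-oxirane, its trans arrangement comes from the E-alkene, and the near-neutral bicarbonate buffer spares the base-labile β,γ-unsaturated ketone and the β,γ-epoxy ketone.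

**Step 5**
Reactants: 10 8-methoxy-7-{[(2R,3R)-3-methyl-3-(4-methyl-2-oxopent-3-en-1-yl)oxiran-2-yl]methoxy}-2H-chromen-2-one
Product: 11 7-({(2R,3R)-3-[(2R)-2-hydroxy-4-methylpent-3-en-1-yl]-3-methyloxiran-2-yl}methoxy)-8-methoxy-2H-chromen-2-one
Conditions: (S)-2-methyl-CBS-oxazaborolidine (0.5 equiv), catecholborane (1.5 equiv), toluene, −78 °C; MeOH, then pH 7 buffer
Reagents that add atoms: none
Why: Corey–Bakshi–Shibata reduction: the (S)-oxazaborolidine binds the ketone with the alkenyl group as the large substituent and delivers hydride from catecholborane to the face that gives the (5'R)-allylic alcohol by clean 1,2-reduction, while oxirane, lactone and coumarin alkene are inert at −78 °C.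

**Compound list**
1 | 2,4-dihydroxy-3-methoxybenzaldehyde | O=Cc1ccc(O)c(OC)c1O | starting material
2 | ethyl (triphenylphosphoranylidene)acetate | CCOC(=O)C=P(c1ccccc1)(c1ccccc1)c1ccccc1 | starting material
3 | ethyl (2E)-3-(2,4-dihydroxy-3-methoxyphenyl)prop-2-enoate | CCOC(=O)/C=C/c1ccc(O)c(OC)c1O | intermediate
4 | ethyl (2Z)-3-(2,4-dihydroxy-3-methoxyphenyl)prop-2-enoate | CCOC(=O)/C=C\c1ccc(O)c(OC)c1O | intermediate
5 | 7-hydroxy-8-methoxy-2H-chromen-2-one | COc1c(O)ccc2ccc(=O)oc12 | intermediate
6 | 3-methylbut-2-enoyl chloride | CC(C)=CC(=O)Cl | starting material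
7 | isoprene (2-methylbuta-1,3-diene) | C=CC(C)=C | starting material
8 | (2E)-1-chloro-3,7-dimethylocta-2,6-dien-5-one | ClC/C=C(\C)CC(=O)C=C(C)C | intermediate
9 | 7-{[(2E)-3,7-dimethyl-5-oxoocta-2,6-dien-1-yl]oxy}-8-methoxy-2H-chromen-2-one | COc1c(OC/C=C(\C)CC(=O)C=C(C)C)ccc2ccc(=O)oc12 | intermediate
10 | 8-methoxy-7-{[(2R,3R)-3-methyl-3-(4-methyl-2-oxopent-3-en-1-yl)oxiran-2-yl]methoxy}-2H-chromen-2-one | COc1c(OC[C@H]2O[C@]2(C)CC(=O)C=C(C)C)ccc2ccc(=O)oc12 | intermediate
11 | 7-({(2R,3R)-3-[(2R)-2-hydroxy-4-methylpent-3-en-1-yl]-3-methyloxiran-2-yl}methoxy)-8-methoxy-2H-chromen-2-one | COc1c(OC[C@H]2O[C@]2(C)C[C@@H](O)C=C(C)C)ccc2ccc(=O)oc12 | target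

**Total steps:** 5. **Longest linear sequence:** 4 (steps 2, 3, 4, 5 from 6 and 7; equally steps 1, 3, 4, 5 from 1).

**Steps most likely to fail**

Step 2 (chloroacylation of isoprene). The E-selectivity rests on kinetic 1,4-capture; the crude product can also contain the tertiary 1,2-adduct, some Z-chloride and isoprene oligomers, and a Z-ether would be hard to remove from 9. The fallback builds the chain with a geometry-secure vinylogous aldol reaction; it sets out from 6 (and uses 5) and comes back at 9. Methanolysis of 6 gives methyl 3-methylbut-2-enoate F1. LiN(i-Pr)2 and Me3SiCl in THF at −78 °C convert it into the silyl dienolate [(1-methoxy-3-methylbuta-1,3-dien-1-yl)oxy]trimethylsilane F2. BF3·OEt2-mediated vinylogous Mukaiyama aldol addition of F2 to 3-methylbut-2-enal gives racemic methyl (2E)-5-hydroxy-3,7-dimethylocta-2,6-dienoate F3. Reduction with i-Bu2AlH gives (2E)-3,7-dimethylocta-2,6-diene-1,5-diol F4. Mitsunobu coupling (PPh3, DIAD, THF, 0 °C) of its primary allylic hydroxyl with 5 gives racemic 7-{[(2E)-5-hydroxy-3,7-dimethylocta-2,6-dien-1-yl]oxy}-8-methoxy-2H-chromen-2-one F5. Dess–Martin periodinane with NaHCO3 in CH2Cl2 oxidizes F5 to 9.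

Step 4 (Shi epoxidation). The doubly activated C4' methylene makes 9 and 10 prone to enolization, with loss of the aryloxide or opening of the oxirane, and the enantioselectivity on this allylic aryl ether may fall short. The fallback gives up asymmetric epoxidation and lets the reduction sort the isomers; it sets out from 9 and comes back at 11. Buffered mCPBA (NaHCO3, CH2Cl2, 0 °C) epoxidizes the same alkene without base and gives 10 together with its mirror image, 8-methoxy-7-{[(2S,3S)-3-methyl-3-(4-methyl-2-oxopent-3-en-1-yl)oxiran-2-yl]methoxy}-2H-chromen-2-one F6. Reduction of this racemate under the conditions of step 5 gives 11 and the diastereomer 7-({(2S,3S)-3-[(2R)-2-hydroxy-4-methylpent-3-en-1-yl]-3-methyloxiran-2-yl}methoxy)-8-methoxy-2H-chromen-2-one F7. These are separated by chromatography, at the cost of half the material.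

Step 5 (CBS reduction). The two ketone substituents (2-methylprop-1-enyl against a β-branched CH2) may be told apart poorly, and the neighboring oxirane may oppose the catalyst. The fallback replaces reagent control by separation and inversion; it sets out from 10 and comes back at 11. Luche reduction (NaBH4, CeCl3·7H2O, MeOH, −78 °C) gives 11 and its epimer 7-({(2R,3R)-3-[(2S)-2-hydroxy-4-methylpent-3-en-1-yl]-3-methyloxiran-2-yl}methoxy)-8-methoxy-2H-chromen-2-one F8, which are separated. F8 is inverted by Mitsunobu esterification (4-nitrobenzoic acid, PPh3, DIAD) to (2R)-1-[(2R,3R)-3-{[(8-methoxy-2-oxo-2H-chromen-7-yl)oxy]methyl}-2-methyloxiran-2-yl]-4-methylpent-3-en-2-yl 4-nitrobenzoate F9. Brief methanolysis (K2CO3, MeOH, 0 °C) releases 11.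

**Further compounds**
F1 | step 2 | methyl 3-methylbut-2-enoate | COC(=O)C=C(C)C
F2 | step 2 | [(1-methoxy-3-methylbuta-1,3-dien-1-yl)oxy]trimethylsilane (mixture of ketene acetal geometries) | COC(=CC(C)=C)O[Si](C)(C)C
F3 | step 2 | methyl (2E)-5-hydroxy-3,7-dimethylocta-2,6-dienoate (racemic) | COC(=O)/C=C(\C)CC(O)C=C(C)C
F4 | step 2 | (2E)-3,7-dimethylocta-2,6-diene-1,5-diol (racemic) | OC/C=C(\C)CC(O)C=C(C)C
F5 | step 2 | 7-{[(2E)-5-hydroxy-3,7-dimethylocta-2,6-dien-1-yl]oxy}-8-methoxy-2H-chromen-2-one (racemic) | COc1c(OC/C=C(\C)CC(O)C=C(C)C)ccc2ccc(=O)oc12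
F6 | step 4 | 8-methoxy-7-{[(2S,3S)-3-methyl-3-(4-methyl-2-oxopent-3-en-1-yl)oxiran-2-yl]methoxy}-2H-chromen-2-one | COc1c(OC[C@@H]2O[C@@]2(C)CC(=O)C=C(C)C)ccc2ccc(=O)oc12
F7 | step 4 | 7-({(2S,3S)-3-[(2R)-2-hydroxy-4-methylpent-3-en-1-yl]-3-methyloxiran-2-yl}methoxy)-8-methoxy-2H-chromen-2-one | COc1c(OC[C@@H]2O[C@@]2(C)C[C@@H](O)C=C(C)C)ccc2ccc(=O)oc12
F8 | step 5 | 7-({(2R,3R)-3-[(2S)-2-hydroxy-4-methylpent-3-en-1-yl]-3-methyloxiran-2-yl}methoxy)-8-methoxy-2H-chromen-2-one | COc1c(OC[C@H]2O[C@]2(C)C[C@H](O)C=C(C)C)ccc2ccc(=O)oc12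
F9 | step 5 | (2R)-1-[(2R,3R)-3-{[(8-methoxy-2-oxo-2H-chromen-7-yl)oxy]methyl}-2-methyloxiran-2-yl]-4-methylpent-3-en-2-yl 4-nitrobenzoate | COc1c(OC[C@H]2O[C@]2(C)C[C@@H](OC(=O)c3ccc(cc3)[N+](=O)[O-])C=C(C)C)ccc2ccc(=O)oc12
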